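**Retrosynthetic overview**
- The plan rests on the two 3-methylbut-2-enyl chains at C2' and C6' of ring B (the pendant benzene ring). Their trisubstituted C=C bonds lie ortho and para to the free C3' hydroxyl and are acid-sensitive, so both are made last by double cross-metathesis of diallyl diphenol 12 with 2-methylbut-2-ene.
- 12 comes from trimethyl ether 11 by thiolate O-demethylation, which should cleave the C6 methyl ether of ring A and only one of the two equivalent methyl ethers of ring B.
- The C1'–C2 biaryl bond of 11 is made by Negishi coupling of the di-ortho-allyl aryl triflate 7 with 2-zincated 6-methoxybenzofuran 10.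
- 7 comes from mirror-symmetric 3,5-dimethoxyphenol by two O-allylation/Claisen cycles at the C1' oxygen, each giving a single regioisomer, followed by triflation.
- No ring is formed: ring B is bought as 3,5-dimethoxyphenol and the benzofuran (benzo ring A, furan ring C) as 6-methoxy-1-benzofuran.

Key step: step 8

Assumption: ring B is numbered with C1' at the carbon bonded to C2 of the benzofuran, C3' at the free hydroxyl and C5' at the methoxy group; 6-methoxy-1-benzofuran, sodium ethanethiolate and Tf2O are treated as bought compounds.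

**Step 1**
Reactants: 1 3,5-dimethoxyphenol; 2 allyl bromide
Product: 3 1,3-dimethoxy-5-(prop-2-en-1-yloxy)benzene
Conditions: K2CO3, acetone, reflux
Reagents that add atoms: allyl bromide (2), C=CCBr
Why: Williamson ether synthesis of a phenoxide with a reactive allylic bromide should give the allyl aryl ether cleanly.

**Step 2**
Reactants: 3 1,3-dimethoxy-5-(prop-2-en-1-yloxy)benzene
Product: 4 3,5-dimethoxy-2-(prop-2-en-1-yl)phenol
Conditions: N,N-diethylaniline, 190 °C
Reagents that add atoms: none
Why: Aromatic Claisen rearrangement ([3,3]-sigmatropic shift, then tautomerization of the dienone) should deliver the allyl group to an ortho carbon, and the mirror symmetry of 3 makes the two ortho carbons equivalent, so one product is expected.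

**Step 3**
Reactants: 4 3,5-dimethoxy-2-(prop-2-en-1-yl)phenol; 2 allyl bromide
Product: 5 1,5-dimethoxy-2-(prop-2-en-1-yl)-3-(prop-2-en-1-yloxy)benzene
Conditions: K2CO3, acetone, reflux
Reagents that add atoms: allyl bromide (2), C=CCBr
Why: Williamson ether synthesis on the mono-ortho-substituted phenol, which remains nucleophilic enough for an allylic bromide.

**Step 4**
Reactants: 5 1,5-dimethoxy-2-(prop-2-en-1-yl)-3-(prop-2-en-1-yloxy)benzene
Product: 6 3,5-dimethoxy-2,6-di(prop-2-en-1-yl)phenol
Conditions: N,N-diethylaniline, 190–200 °C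
Reagents that add atoms: none
Why: Second aromatic Claisen rearrangement, in which only one ortho carbon still carries a hydrogen and can tautomerize, so the allyl group should end up there and give the 2,6-diallylphenol.

**Step 5**
Reactants: 6 3,5-dimethoxy-2,6-di(prop-2-en-1-yl)phenol
Product: 7 3,5-dimethoxy-2,6-di(prop-2-en-1-yl)phenyl trifluoromethanesulfonate
Conditions: Tf2O, pyridine, CH2Cl2, −20 → 0 °C
Reagents that add atoms: trifluoromethanesulfonic anhydride (Tf2O), O=S(=O)(OS(=O)(=O)C(F)(F)F)C(F)(F)F
Why: O-sulfonylation with the small, very electrophilic anhydride should reach even a phenol flanked by two allyl groups, and pyridine takes up the triflic acid so that the alkenes are not protonated.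

**Step 6**
Reactants: 8 6-methoxy-1-benzofuran; 7 3,5-dimethoxy-2,6-di(prop-2-en-1-yl)phenyl trifluoromethanesulfonate
Product: 11 2-[3,5-dimethoxy-2,6-di(prop-2-en-1-yl)phenyl]-6-methoxy-1-benzofuran, via 2-lithio-6-methoxy-1-benzofuran 9 (not isolated), via chloro(6-methoxy-1-benzofuran-2-yl)zinc 10 (not isolated)
Conditions: 8 (1.5 equiv), n-BuLi, THF, −78 °C; ZnCl2, −78 °C → rt; then 7, Pd2(dba)3 (cat.), XPhos, THF, 60 °C
Reagents that add atoms: none
Why: Lithiation at C2 (the most acidic C–H of benzofuran, well ahead of the positions next to the methoxy group), transmetalation to zinc and Negishi cross-coupling with the aryl triflate under a bulky biarylphosphine/zerovalent palladium catalyst should forge the hindered C1'–C2 bond, and the base-free organozinc conditions should leave the allyl groups unisomerized.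

**Step 7**
Reactants: 11 2-[3,5-dimethoxy-2,6-di(prop-2-en-1-yl)phenyl]-6-methoxy-1-benzofuran
Product: 12 2-[3-hydroxy-5-methoxy-2,6-di(prop-2-en-1-yl)phenyl]-1-benzofuran-6-ol
Conditions: NaSEt (5 equiv), degassed DMF, 130 °C; then 1 M HCl, 0 °C
Reagents that add atoms: none
Why: Nucleophilic O-demethylation of aryl methyl ethers (SN2 attack of ethanethiolate at the methyl carbon) should cleave the C6 ether of ring A and one of the two equivalent ethers of ring B, and should then stop, because loss of the second ring-B methyl would require a resorcinolate dianion as leaving group, as in the known selective mono-demethylation of resorcinol dimethyl ethers; the soft, weakly basic thiolate should not touch the allyl groups.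

**Step 8**
Reactants: 12 2-[3-hydroxy-5-methoxy-2,6-di(prop-2-en-1-yl)phenyl]-1-benzofuran-6-ol; 13 2-methylbut-2-ene
Product: 14 2-[3-hydroxy-5-methoxy-2,6-bis(3-methylbut-2-en-1-yl)phenyl]-1-benzofuran-6-ol
Conditions: RuCl2(=CHPh)(PCy3)(H2IMes) (second-generation Grubbs catalyst, 5–10 mol %), 2-methylbut-2-ene as solvent (minimum CH2Cl2 to dissolve 12), 35–40 °C, sealed tube
Reagents that add atoms: 2-methylbut-2-ene (13), CC=C(C)C
Why: Olefin cross-metathesis: 2-methylbut-2-ene turns the ruthenium benzylidene into isopropylidene and ethylidene carbenes, and [2+2] cycloaddition of each terminal allyl C=C to the carbene followed by cycloreversion of the ruthenacyclobutane exchanges the terminal CH2 for C(CH3)2 with loss of propene. The closest known reaction type is the cross-metathesis of allylarenes, free ortho-allylphenols included, with 2-methylbut-2-ene to give prenylarenes. No ring is closed and no stereocentre is formed, and each new alkene carries two identical methyl groups, so no E/Z question arises. The step needs cross- over homo-metathesis at both allyl groups and no migration of the double bonds into conjugation with ring B; the large excess of 2-methylbut-2-ene as solvent should secure the first and the mild temperature the second, while the hindered trisubstituted prenyl alkenes should not re-enter the cycle. The two allyl groups stand 1,3 on ring B, so joining them would demand a strained bridged ring, and the C2=C3 bond of the benzofuran is aromatic and inert.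

**Compound list**
1 | 3,5-dimethoxyphenol | COc1cc(O)cc(OC)c1 | starting material
2 | allyl bromide (3-bromoprop-1-ene) | C=CCBr | starting material
3 | 1,3-dimethoxy-5-(prop-2-en-1-yloxy)benzene | C=CCOc1cc(OC)cc(OC)c1 | intermediate
4 | 3,5-dimethoxy-2-(prop-2-en-1-yl)phenol | C=CCc1c(O)cc(OC)cc1OC | intermediate
5 | 1,5-dimethoxy-2-(prop-2-en-1-yl)-3-(prop-2-en-1-yloxy)benzene | C=CCOc1cc(OC)cc(OC)c1CC=C | intermediate
6 | 3,5-dimethoxy-2,6-di(prop-2-en-1-yl)phenol | C=CCc1c(O)c(CC=C)c(OC)cc1OC | intermediate
7 | 3,5-dimethoxy-2,6-di(prop-2-en-1-yl)phenyl trifluoromethanesulfonate | C=CCc1c(OS(=O)(=O)C(F)(F)F)c(CC=C)c(OC)cc1OC | intermediate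
8 | 6-methoxy-1-benzofuran | COc1ccc2ccoc2c1 | starting material
9 | 2-lithio-6-methoxy-1-benzofuran | COc1ccc2cc([Li])oc2c1 | intermediate
10 | chloro(6-methoxy-1-benzofuran-2-yl)zinc | COc1ccc2cc([Zn]Cl)oc2c1 | intermediate
11 | 2-[3,5-dimethoxy-2,6-di(prop-2-en-1-yl)phenyl]-6-methoxy-1-benzofuran | COc1ccc2cc(-c3c(CC=C)c(OC)cc(OC)c3CC=C)oc2c1 | intermediate
12 | 2-[3-hydroxy-5-methoxy-2,6-di(prop-2-en-1-yl)phenyl]-1-benzofuran-6-ol | COc1cc(O)c(CC=C)c(-c2cc3ccc(O)cc3o2)c1CC=C | intermediate
13 | 2-methylbut-2-ene | CC=C(C)C | starting material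
14 | 2-[3-hydroxy-5-methoxy-2,6-bis(3-methylbut-2-en-1-yl)phenyl]-1-benzofuran-6-ol | COc1cc(O)c(CC=C(C)C)c(-c2cc3ccc(O)cc3o2)c1CC=C(C)C | target

**Step count**
Total steps: 8. Longest linear sequence: 8 steps (steps 1–8; the benzofuran partner 8 is bought and metalated in the flask in step 6).

**Steps most likely to fail**

Step 8. The risk is migration of the allyl double bonds into conjugation with ring B under ruthenium hydride catalysis, stalling after exchange at only one allyl group, and scrambling to but-2-enyl ends. The fallback abandons metathesis for oxidative cleavage and olefination. It sets out from 12. TBSCl and imidazole in DMF should give 6-[(tert-butyldimethylsilyl)oxy]-2-{3-[(tert-butyldimethylsilyl)oxy]-5-methoxy-2,6-di(prop-2-en-1-yl)phenyl}-1-benzofuran F1. Lemieux–Johnson cleavage (catalytic OsO4, NaIO4, 2,6-lutidine, dioxane–water) of both terminal alkenes should give 2,2'-{4-[(tert-butyldimethylsilyl)oxy]-2-{6-[(tert-butyldimethylsilyl)oxy]-1-benzofuran-2-yl}-6-methoxy-1,3-phenylene}diacetaldehyde F2. Double Wittig olefination with isopropylidenetriphenylphosphorane (from isopropyltriphenylphosphonium iodide and n-BuLi, THF, −78 → 0 °C) should give 6-[(tert-butyldimethylsilyl)oxy]-2-{3-[(tert-butyldimethylsilyl)oxy]-5-methoxy-2,6-bis(3-methylbut-2-en-1-yl)phenyl}-1-benzofuran F3. Bu4NF buffered with AcOH in THF at 0 °C then frees both phenols without strong acid, and the fallback rejoins the route at 14.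

Step 6. The risk is crowding at palladium when the di-ortho-allyl aryl group and the benzofuranyl group must meet in transmetalation and reductive elimination, so that S–O cleavage of the triflate, homocoupling of the zinc reagent or palladium hydride isomerization of the allyl groups takes over. The fallback transfers a slim alkynyl group instead and builds furan ring C. It sets out from 7. Sonogashira coupling with ethynyltrimethylsilane (PdCl2(PPh3)2, CuI, Et3N, DMF, 80 °C) should give {[3,5-dimethoxy-2,6-di(prop-2-en-1-yl)phenyl]ethynyl}trimethylsilane F4. K2CO3 in MeOH should give 3-ethynyl-1,5-dimethoxy-2,4-di(prop-2-en-1-yl)benzene F5. Tandem Sonogashira coupling and 5-endo cyclization with bought 4-iodobenzene-1,3-diol (Oc1ccc(I)c(O)c1; PdCl2(PPh3)2, CuI, Et3N, DMF, 60–80 °C) should give 2-[3,5-dimethoxy-2,6-di(prop-2-en-1-yl)phenyl]-1-benzofuran-6-ol F6, in which the hydroxyl ortho to iodine has become the furan oxygen and the para hydroxyl is the C6 hydroxyl. NaSEt in DMF as in step 7 then removes one of the two equivalent methyl groups of ring B, and the fallback rejoins the route at 12.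

Step 7. The risk is that cleavage does not stop after one methyl group of ring B, that the allyl double bonds migrate into conjugation under the hot basic conditions, and that thiyl radicals add to the terminal alkenes. The fallback differentiates the two ring-B oxygens before the coupling and carries both phenols as methoxymethyl acetals, so that no methyl ether is cleaved late. It sets out from 7. BBr3 (1.0 equiv) in CH2Cl2 at −78 → −20 °C, quenched cold with water, should cleave one of the two equivalent methyl ethers and give 3-hydroxy-5-methoxy-2,6-di(prop-2-en-1-yl)phenyl trifluoromethanesulfonate F7. MOMCl and i-Pr2NEt in CH2Cl2 should give 3-methoxy-5-(methoxymethoxy)-2,6-di(prop-2-en-1-yl)phenyl trifluoromethanesulfonate F8. Bought 1-benzofuran-6-ol (Oc1ccc2ccoc2c1) with NaH and MOMCl in DMF should give 6-(methoxymethoxy)-1-benzofuran F9, which n-BuLi in THF at −78 °C converts into 2-lithio-6-(methoxymethoxy)-1-benzofuran F10 and ZnCl2 into chloro[6-(methoxymethoxy)-1-benzofuran-2-yl]zinc F11. Negishi coupling of F11 with F8 (Pd2(dba)3, XPhos, THF, 60 °C) should give 6-(methoxymethoxy)-2-[3-methoxy-5-(methoxymethoxy)-2,6-di(prop-2-en-1-yl)phenyl]-1-benzofuran F12. HCl in MeOH–THF at rt → 40 °C removes both acetals, and the fallback rejoins the route at 12.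

**Further compounds**
F1 | step 8 | 6-[(tert-butyldimethylsilyl)oxy]-2-{3-[(tert-butyldimethylsilyl)oxy]-5-methoxy-2,6-di(prop-2-en-1-yl)phenyl}-1-benzofuran | COc1cc(O[Si](C)(C)C(C)(C)C)c(CC=C)c(-c2cc3ccc(O[Si](C)(C)C(C)(C)C)cc3o2)c1CC=C
F2 | step 8 | 2,2'-{4-[(tert-butyldimethylsilyl)oxy]-2-{6-[(tert-butyldimethylsilyl)oxy]-1-benzofuran-2-yl}-6-methoxy-1,3-phenylene}diacetaldehyde | COc1cc(O[Si](C)(C)C(C)(C)C)c(CC=O)c(-c2cc3ccc(O[Si](C)(C)C(C)(C)C)cc3o2)c1CC=O
F3 | step 8 | 6-[(tert-butyldimethylsilyl)oxy]-2-{3-[(tert-butyldimethylsilyl)oxy]-5-methoxy-2,6-bis(3-methylbut-2-en-1-yl)phenyl}-1-benzofuran | COc1cc(O[Si](C)(C)C(C)(C)C)c(CC=C(C)C)c(-c2cc3ccc(O[Si](C)(C)C(C)(C)C)cc3o2)c1CC=C(C)C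
F4 | step 6 | {[3,5-dimethoxy-2,6-di(prop-2-en-1-yl)phenyl]ethynyl}trimethylsilane | C=CCc1c(C#C[Si](C)(C)C)c(CC=C)c(OC)cc1OC
F5 | step 6 | 3-ethynyl-1,5-dimethoxy-2,4-di(prop-2-en-1-yl)benzene | C=CCc1c(C#C)c(CC=C)c(OC)cc1OC
F6 | step 6 | 2-[3,5-dimethoxy-2,6-di(prop-2-en-1-yl)phenyl]-1-benzofuran-6-ol | COc1cc(OC)c(CC=C)c(-c2cc3ccc(O)cc3o2)c1CC=C
F7 | step 7 | 3-hydroxy-5-methoxy-2,6-di(prop-2-en-1-yl)phenyl trifluoromethanesulfonate | C=CCc1c(OS(=O)(=O)C(F)(F)F)c(CC=C)c(O)cc1OC
F8 | step 7 | 3-methoxy-5-(methoxymethoxy)-2,6-di(prop-2-en-1-yl)phenyl trifluoromethanesulfonate | C=CCc1c(OS(=O)(=O)C(F)(F)F)c(CC=C)c(OCOC)cc1OC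
F9 | step 7 | 6-(methoxymethoxy)-1-benzofuran | COCOc1ccc2ccoc2c1
F10 | step 7 | 2-lithio-6-(methoxymethoxy)-1-benzofuran | COCOc1ccc2cc([Li])oc2c1
F11 | step 7 | chloro[6-(methoxymethoxy)-1-benzofuran-2-yl]zinc | COCOc1ccc2cc([Zn]Cl)oc2c1
F12 | step 7 | 6-(methoxymethoxy)-2-[3-methoxy-5-(methoxymethoxy)-2,6-di(prop-2-en-1-yl)phenyl]-1-benzofuran | COCOc1ccc2cc(-c3c(CC=C)c(OC)cc(OCOC)c3CC=C)oc2c1
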